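**Plan**

Rings: A is the dimethoxybenzene ring and B its lactone ring (unprimed atoms); D is the benzene ring and C the lactone ring of the 7-oxycoumarin half (primed atoms).
Retrosynthesis: the C2' carbonyl oxygen is removed first (ring C back to a 2H-chromene), then C4'–C4a' and O1'–C2' are cut to an aryl propargyl ether on ring D. Next C3=C4 and O1–C2 of ring B are cut to an aryloxyacetic acid and 2-hydroxy-4,5-dimethoxybenzaldehyde, and last the two O–CH2 bonds at resorcinol.
Forward: resorcinol is mono-propargylated and converted into the aryloxyacetic acid; ring B is closed onto ring A by a Perkin-type condensation; ring C is then closed onto ring D by propargyl Claisen rearrangement and oxa-6π electrocyclisation; one allylic oxidation gives the second lactone.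
Enabling feature: ring C (O1', C2', C3', C4', C4a', C8a') is fused to ring D with O1' on C8a' meta to the diaryl ether oxygen on C7', the 1,3-dioxygenation of resorcinol. O1' can therefore carry C2'–C4' as a propargyl group and deliver C4' to C4a' at the 2H-chromene oxidation level.
Stereochemistry: the target has no stereocentre; only the regiochemistry on ring D has to be controlled.

Key step: step 5

Assumption: the 3-coumarinyloxy substituent on ring D is taken to direct the sigmatropic shift as a methoxy group does, that is, mainly to the ring carbon para to it.

**Route**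

Step 1
Reactants: 1 resorcinol; 2 propargyl bromide
Product: 3 3-(prop-2-yn-1-yloxy)phenol
Conditions: K2CO3 (1 equiv), resorcinol (3 equiv), acetone, reflux
Reagents that add atoms: none
Why: Williamson ether synthesis (SN2 displacement of the propargylic bromide by the phenoxide), in which the excess of resorcinol suppresses bis-alkylation and the unreacted diol is washed out with water.

Step 2
Reactants: 3 3-(prop-2-yn-1-yloxy)phenol; 4 ethyl bromoacetate
Product: 5 ethyl 2-[3-(prop-2-yn-1-yloxy)phenoxy]acetate
Conditions: K2CO3, acetone, reflux
Reagents that add atoms: none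
Why: Williamson O-alkylation of the remaining phenol by the activated α-bromo ester under carbonate conditions that leave the terminal alkyne alone.

Step 3
Reactants: 5 ethyl 2-[3-(prop-2-yn-1-yloxy)phenoxy]acetate
Product: 6 2-[3-(prop-2-yn-1-yloxy)phenoxy]acetic acid
Conditions: LiOH·H2O, THF/H2O, rt; then 1 M HCl
Reagents that add atoms: lithium hydroxide, [Li+].[OH-]
Why: Saponification of the ethyl ester by acyl–oxygen cleavage at room temperature, mild enough not to isomerise the propargyl ether to an allenyl ether.

Step 4
Reactants: 6 2-[3-(prop-2-yn-1-yloxy)phenoxy]acetic acid; 7 2-hydroxy-4,5-dimethoxybenzaldehyde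
Product: 10 6,7-dimethoxy-3-[3-(prop-2-yn-1-yloxy)phenoxy]-2H-chromen-2-one, via mixed anhydride 8 (not isolated), via aryl ester 9 (not isolated)
Conditions: Ac2O, Et3N, 110–120 °C
Reagents that add atoms: none
Why: Perkin–Oglialoro condensation, in which the acid is activated as mixed anhydride 8 and transferred to the phenol as ester 9, whose α-CH2 (acidified by the ester and aryloxy groups) undergoes intramolecular aldol condensation with the ortho-formyl group to close lactone ring B well below the temperature of the propargyl Claisen rearrangement.

Step 5
Reactants: 10 6,7-dimethoxy-3-[3-(prop-2-yn-1-yloxy)phenoxy]-2H-chromen-2-one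
Product: 14 3-(2H-chromen-7-yloxy)-6,7-dimethoxy-2H-chromen-2-one, via allenyl dienone 11 (not isolated), via allenylphenol 12 (not isolated), via quinone methide 13 (not isolated)
Conditions: PhNEt2 (degassed), 200–210 °C, Ar
Reagents that add atoms: none
Why: On heating, a [3,3]-sigmatropic (aromatic propargyl Claisen) shift breaks O1'–C2' and forms C4'–C4a' at the ring D carbon para to the coumarinyloxy group, giving allenyl dienone 11, which tautomerises to allenylphenol 12; a 1,5-hydrogen shift from the phenolic OH to the central allene carbon then gives the (Z)-quinone methide 13. Ring C closes by a thermal disrotatory oxa-6π electrocyclisation of 13 in which the carbonyl oxygen O1' bonds to the vinyl terminus C2', giving the six-membered 2H-pyran ring. The closest known reaction type is the thermal rearrangement of aryl propargyl ethers to 2H-chromenes in N,N-dialkylaniline solvents. No stereocentre remains in the product: the sp3 centre of 11 is lost on tautomerisation, and the Z geometry of 13, set by the intramolecular hydrogen transfer, is consumed in the ring closure. The step needs regioselectivity for the carbon para to the aryloxy oxygen over the carbon flanked by both oxygens, which rests on the crowding of that doubly ortho-substituted position and the known preference of meta-alkoxy aryl ethers for the para position, any 5-oxygenated isomer being removed by chromatography; it also needs chromene rather than 2-methylbenzofuran formation, which the fluoride-free, weakly basic amine medium secures. Since nothing but heat and a high-boiling amine is involved, lactone ring B and the two methoxy groups on ring A are not at risk.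

Step 6
Reactants: 14 3-(2H-chromen-7-yloxy)-6,7-dimethoxy-2H-chromen-2-one
Product: 15 daphnoretin methyl ether, 6,7-dimethoxy-3-[(2-oxo-2H-chromen-7-yl)oxy]-2H-chromen-2-one
Conditions: pyridinium chlorochromate [C5H5NH][CrO3Cl], Celite, CH2Cl2, reflux
Reagents that add atoms: pyridinium chlorochromate, [O-][Cr](=O)(=O)Cl.c1cc[nH+]cc1
Why: Allylic oxidation of the O–CH2 group of a 2H-chromene by hexavalent chromium, a standard chromene-to-coumarin conversion driven by formation of the aromatic 2-pyranone, to which the existing lactone, the diaryl ether and the methoxy groups are inert.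

**Compound list**

1 | resorcinol | Oc1cccc(O)c1 | starting material
2 | propargyl bromide (3-bromoprop-1-yne) | C#CCBr | starting material
3 | 3-(prop-2-yn-1-yloxy)phenol | C#CCOc1cccc(O)c1 | intermediate
4 | ethyl bromoacetate | CCOC(=O)CBr | starting material
5 | ethyl 2-[3-(prop-2-yn-1-yloxy)phenoxy]acetate | CCOC(=O)COc1cccc(OCC#C)c1 | intermediate
6 | 2-[3-(prop-2-yn-1-yloxy)phenoxy]acetic acid | OC(=O)COc1cccc(OCC#C)c1 | intermediate
7 | 2-hydroxy-4,5-dimethoxybenzaldehyde | COc1cc(O)c(C=O)cc1OC | starting material
8 | acetic 2-[3-(prop-2-yn-1-yloxy)phenoxy]acetic anhydride (mixed anhydride) | CC(=O)OC(=O)COc1cccc(OCC#C)c1 | intermediate (not isolated)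
9 | 2-formyl-4,5-dimethoxyphenyl 2-[3-(prop-2-yn-1-yloxy)phenoxy]acetate (aryl ester) | COc1cc(OC(=O)COc2cccc(OCC#C)c2)c(C=O)cc1OC | intermediate (not isolated)
10 | 6,7-dimethoxy-3-[3-(prop-2-yn-1-yloxy)phenoxy]-2H-chromen-2-one | COc1cc2cc(Oc3cccc(OCC#C)c3)c(=O)oc2cc1OC | intermediate
11 | 6,7-dimethoxy-3-{[3-oxo-4-(propa-1,2-dien-1-yl)cyclohexa-1,5-dien-1-yl]oxy}-2H-chromen-2-one (allenyl dienone, racemic) | COc1cc2cc(OC3=CC(=O)C(C=C=C)C=C3)c(=O)oc2cc1OC | intermediate (not isolated)
12 | 3-[3-hydroxy-4-(propa-1,2-dien-1-yl)phenoxy]-6,7-dimethoxy-2H-chromen-2-one (allenylphenol) | COc1cc2cc(Oc3ccc(C=C=C)c(O)c3)c(=O)oc2cc1OC | intermediate (not isolated)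
13 | 6,7-dimethoxy-3-{[(4Z)-3-oxo-4-(prop-2-en-1-ylidene)cyclohexa-1,5-dien-1-yl]oxy}-2H-chromen-2-one (quinone methide) | COc1cc2cc(OC3=CC(=O)/C(=C\C=C)C=C3)c(=O)oc2cc1OC | intermediate (not isolated)
14 | 3-(2H-chromen-7-yloxy)-6,7-dimethoxy-2H-chromen-2-one | COc1cc2cc(Oc3ccc4C=CCOc4c3)c(=O)oc2cc1OC | intermediate
15 | daphnoretin methyl ether, 6,7-dimethoxy-3-[(2-oxo-2H-chromen-7-yl)oxy]-2H-chromen-2-one | COc1cc2cc(Oc3ccc4ccc(=O)oc4c3)c(=O)oc2cc1OC | target

**Count and risks**

Total step count: 6. Longest linear sequence: 6 steps (resorcinol to target; aldehyde 7 enters at step 4).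

Steps most likely to fail:

1. Step 5. The sigmatropic shift may leak to the ring D carbon between the two oxygens, and the 2-unsubstituted chromene may polymerise during prolonged heating at about 200 °C. Fallback: setting out from propargyl ether 10, the ring would be closed at room temperature by 6-endo hydroarylation of the alkyne with Ph3PAuNTf2 (monovalent gold, a few mol %) in CH2Cl2. This is an electrophilic, Friedel–Crafts-type pathway that attacks the less hindered carbon para to the aryloxy group and forms C4'–C4a' without breaking O1'–C2'. It comes back to the route at chromene 14; no new compound arises on this path (F0).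

2. Step 6. The allylic oxidation may stall, or the electron-rich chromene may degrade oxidatively before the lactone is reached. Fallback: setting out from chromene 14, hydride abstraction with DDQ in CH2Cl2/H2O would give the benzopyrylium ion, which water traps as the racemic lactol 3-[(2-hydroxy-2H-chromen-7-yl)oxy]-6,7-dimethoxy-2H-chromen-2-one F1. Oxidation of F1 with catalytic TEMPO and PhI(OAc)2 in CH2Cl2 would then give the lactone, coming back to the route at target 15.

3. Step 4. The acetyl donor may compete in the condensation (acetic anhydride itself condensing with the aldehyde to a 3-unsubstituted coumarin), and the intramolecular aldol closure may be sluggish at a temperature kept low for the sake of the propargyl ether. Fallback: setting out from acid 6, oxalyl chloride with catalytic DMF in CH2Cl2 would give 2-[3-(prop-2-yn-1-yloxy)phenoxy]acetyl chloride F2. F2 would acylate the phenol of aldehyde 7 (Et3N, CH2Cl2, 0 °C) to give aryl ester 9, this time isolated, and DBU in MeCN at room temperature would effect the intramolecular aldol condensation, coming back to the route at coumarin 10.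

**Further compounds**

F0 | step 5 | none | none
F1 | step 6 | 3-[(2-hydroxy-2H-chromen-7-yl)oxy]-6,7-dimethoxy-2H-chromen-2-one (racemic lactol) | COc1cc2cc(Oc3ccc4C=CC(O)Oc4c3)c(=O)oc2cc1OC
F2 | step 4 | 2-[3-(prop-2-yn-1-yloxy)phenoxy]acetyl chloride | ClC(=O)COc1cccc(OCC#C)c1
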